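## Analysis of the target

Pleiogenone A (11) is a cyclohex-2-en-1-one. C1 is the ketone, C2=C3 the enone double bond, C4 (S) a secondary allylic alcohol, C5 (R) a secondary alcohol, and C6 (R) a tertiary alcohol that also carries the (8Z)-heptadec-8-en-1-yl chain. The three stereocentres are contiguous: the hydroxyls at C5 and C6 are cis, the hydroxyl at C4 is trans to that at C5, so the chain is cis to O4. The four ring oxygens form two pairs: a 1,4-pair across C2=C3 (O1 as C=O, O4 as OH, a γ-hydroxy enone) and a cis-1,2-pair (O5, O6) on the opposite face. This is the pattern left when an O–O bridge from C1 to C4, anti to a cis-5,6-diol on a cyclohexene ring, is opened by loss of the hydrogen at C1; without the chain, that bridged ring has a mirror plane through the C2=C3 and C5–C6 bonds. The chain is C2–C18 of oleic acid, so it is available as an electrophile by decarboxylation. Sensitive groups are the β-hydroxy ketone/γ-hydroxy enone array (base-induced elimination, then aromatisation), the tertiary α-ketol (acyloin shifts), and the isolated Z alkene (isomerised by thiyl or iodine radicals, attacked by OsO4, peracids, 1O2 and H2/Pd). The difficulty is the C6 carbinol, which is quaternary and flanked by the ketone and a stereocentre, together with setting three adjacent oxygenated centres in absolute terms and joining an unactivated C17 chain to this hindered carbon.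

## Retrosynthetic reasoning

11 ⇒ 10. Only protecting groups are removed: the cis-5,6-diol is carried as a dioxolane and O4 as a silyl ether. Both fall in acid, which the base-labile target tolerates better than any basic unmasking.

10 ⇒ 5 + 8 (through 9). The C6–C1′ bond is cut. C6 is the only enolisable position of 5, because the other α-carbon (C2) is vinylic, so the enolate 9 can form at one place only. The cis-fused dioxolane forces the chain to enter trans to O5, so the hydrogen of 5 is replaced with retention. The forward reaction must alkylate a tetrasubstituted α-alkoxy enolate faster than it expels the β-oxygen at C5.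

8 ⇒ 6 (through 7). The C1–C2 bond of oleic acid 6 is cut; decarboxylation gives the chain with its Z double bond already in place. The forward reaction must trap the primary radical by iodine without isomerising the olefin.

5 ⇒ 4. The silyl group on O4 is removed in the retrosynthetic sense; it is needed only to keep O4 from being alkylated and from acting as an internal base.

4 ⇒ 3 (key disconnection). O1 and O4 are reconnected as an O–O bridge and a hydrogen is returned to C1. This reveals the meso endoperoxide 3, in which C1/C4 and C5/C6 are mirror-related. One catalytic operation on 3 therefore has to do three things: create the ketone, free the C4 carbinol, and choose between two enantiotopic C–H bonds, which fixes C4, C5 and C6 at once.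

3 ⇒ 2. The C1–O and C4–O bonds are cut in a [4+2] sense. The diene 2 must take up the O–O unit on the face anti to the dioxolane, which gives O4 trans to O5.

2 ⇒ 1. The dioxolane is removed to give the commercial meso arene cis-dihydrodiol 1, whose two oxygens become O5 and O6.

## Alternatives that were turned down

Alternative 1: The textbook disconnection cuts C6–C1′ and C6–O as two successive enolate reactions on a chiral-pool cyclohexenone carrying the trans-4,5-diol. In the forward sense (−)-quinic acid A1 would be degraded (oxidative cleavage of the exocyclic C–C bond, β-elimination of O3) to a 4,5-bis-silyloxy enone, alkylated with 8, then hydroxylated at C6. It was turned down for three reasons. Natural A1 gives the (4R,5R)-enone A2, the mirror image of what C4/C5 require, so the needed (4S,5S)-enone A3 calls for the unnatural acid or an oxygen transposition. Even from A3, the alkylation to A4 uses the same unactivated iodide and is followed by oxidation of a tetrasubstituted enolate cis to O5. Each step sets at most one stereocentre, and the count exceeds eight steps.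

Alternative 2: Dearomatisation would cut C6–O on an arene and then O4/O5 on the resulting dienone. In the forward sense 2-alkylphenol A5 would undergo hydroxylative dearomatisation with a chiral pentavalent iodine reagent to o-quinol A6, followed by hydroxyl-directed epoxidation of C4=C5 to A7 and hydrolytic opening at the allylic C4. It was turned down because o-quinols without substituents at C2–C5 dimerise by [4+2] addition at a rate that competes with any epoxidation. Asymmetric induction on simple 2-alkylphenols is also limited, an electrophilic epoxidant would have to spare the chain olefin, and the route carries three uncertain steps in a row.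

Alternative 3: An acyclic chiral-pool route would take C4/C5 from tartrate acetonide A8, set C6 by chelation-controlled addition of the chain as a carbon nucleophile to an α-alkoxy ketone, and close C2=C3 by intramolecular aldol condensation of keto aldehyde A9. It was turned down because seven to eight linear steps lead to A9, whose aldehyde has an epimerisable α-stereocentre and a β-alkoxy leaving group under aldol conditions. The ring must also close against a trans-fused dioxolane, and the ketone has two α-oxygens competing for chelation. No step sets more than one stereocentre.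

Key step: step 3

Assumption: the quinine-derived catalyst (9-O-acetylcupreine) is taken to remove the bridgehead proton of 3 that leads to 4; if the sense of induction is the opposite one, its quinidine-derived pseudoenantiomer (9-O-acetylcupreidine) is used instead.

## Route

Step 1
Reactants: 1 cis-cyclohexa-3,5-diene-1,2-diol (meso)
Product: 2 (3aR,7aS)-2,2-dimethyl-3a,7a-dihydro-1,3-benzodioxole (meso, cis-fused acetonide of 1)
Conditions: 2,2-dimethoxypropane, TsOH·H2O (cat.), CH2Cl2, 0 °C; Et3N quench
Reagents that add atoms: 2,2-dimethoxypropane, COC(C)(C)OC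
Why: Transketalisation of a cis-1,2-diol; the short, cold, acid-catalysed exchange is the standard way to protect arene cis-dihydrodiols before they can dehydrate to phenol, and no stereocentre is touched.

Step 2
Reactants: 2 (3aR,7aS)-2,2-dimethyl-3a,7a-dihydro-1,3-benzodioxole
Product: 3 meso-7,8-(isopropylidenedioxy)-2,3-dioxabicyclo[2.2.2]oct-5-ene, O–O bridge anti to the dioxolane
Conditions: O2, tetraphenylporphyrin (cat.), hν (visible), CH2Cl2, −30 °C
Reagents that add atoms: dioxygen (as singlet oxygen), O=O
Why: [4+2] photooxygenation of a cyclic 1,3-diene; the dioxolane blocks one face, so both new C–O bonds form anti to it, which sets O4 trans to O5 while keeping the mirror plane.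

Step 3
Reactants: 3 meso-7,8-(isopropylidenedioxy)-2,3-dioxabicyclo[2.2.2]oct-5-ene
Product: 4 (4S,5R,6R)-4-hydroxy-5,6-(isopropylidenedioxy)cyclohex-2-en-1-one
Conditions: 9-O-acetylcupreine (10 mol %), CH2Cl2, rt
Reagents that add atoms: none
Why: Kornblum–DeLaMare rearrangement: the quinuclidine nitrogen of the catalyst removes the bridgehead proton at C1, antiperiplanar to the O–O bond, in an E2-like step; the O–O bond breaks, C1 becomes the ketone, and O4 leaves as an alkoxide that is protonated. The closest known reaction type is the cinchona-alkaloid-catalysed enantioselective Kornblum–DeLaMare rearrangement of meso bicyclic endoperoxides to γ-hydroxy enones; the achiral amine version is the standard fate of 2,3-dioxabicyclo[2.2.2]octene endoperoxides. No ring is closed; the 1,2-dioxane ring is opened and the carbocycle remains as the cyclohex-2-enone. The two bridgehead C–H bonds of 3 are enantiotopic, so the catalyst's choice between them (6′-OH hydrogen-bonded to the peroxide, chiral pocket around the basic nitrogen) fixes the absolute configuration of C4, C5 and C6 at once; their relative configuration comes from the anti addition in step 2. The step needs enantiotopic-group selectivity and must stop at 4: the rigid bicycle holds both C–H bonds equally antiperiplanar to O–O, so only catalyst recognition differentiates them, and the weak amine base at low loading should spare the base-labile product. One catalytic operation thus delivers the enone, the free C4 carbinol and all three stereocentres of the target.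

Step 4
Reactants: 4 (4S,5R,6R)-4-hydroxy-5,6-(isopropylidenedioxy)cyclohex-2-en-1-one
Product: 5 (4S,5S,6R)-4-(tert-butyldimethylsilyloxy)-5,6-(isopropylidenedioxy)cyclohex-2-en-1-one
Conditions: TBSCl, imidazole, DMF, 0 °C
Reagents that add atoms: tert-butyldimethylsilyl chloride, CC(C)(C)[Si](C)(C)Cl
Why: Silylation of a secondary allylic alcohol under weakly basic conditions; it keeps O4 from being alkylated or acting as an internal base in step 6, and the change of the C5 descriptor is only a priority change.

Step 5
Reactants: 6 oleic acid, (9Z)-octadec-9-enoic acid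
Product: 8 (8Z)-1-iodoheptadec-8-ene, via thiohydroxamate ester 7 (not isolated)
Conditions: 1-hydroxypyridine-2(1H)-thione, DCC, DMAP (cat.), CH2Cl2, 0 °C, dark; then CHI3, benzene, hν (tungsten lamp), rt
Reagents that add atoms: iodoform, IC(I)I
Why: Barton decarboxylative iodination: the thiohydroxamate ester fragments in a radical chain to the primary C17 radical, which abstracts iodine from iodoform; the olefin is eight carbons from the radical, too far to cyclise, and the chain needs no tin or thiol.

Step 6
Reactants: 5 (4S,5S,6R)-4-(tert-butyldimethylsilyloxy)-5,6-(isopropylidenedioxy)cyclohex-2-en-1-one; 8 (8Z)-1-iodoheptadec-8-ene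
Product: 10 (4S,5R,6R)-4-(tert-butyldimethylsilyloxy)-6-[(8Z)-heptadec-8-en-1-yl]-5,6-(isopropylidenedioxy)cyclohex-2-en-1-one, via lithium dienolate 9 (not isolated)
Conditions: LiN(iPr)2, THF, −78 °C; then 8, DMPU, −78 → −30 °C
Reagents that add atoms: none
Why: Enolate alkylation: C6–H is the only α-hydrogen of 5, and in the cross-conjugated dienolate the dioxolane holds the C5–O bond near the nodal plane, so β-elimination is stereoelectronically hampered, as with enolates of tartrate acetonides. The chain must enter trans to O5 to keep the dioxolane cis-fused, which replaces H at C6 with retention and sets the quaternary C6 as R.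

Step 7
Reactants: 10 (4S,5R,6R)-4-(tert-butyldimethylsilyloxy)-6-[(8Z)-heptadec-8-en-1-yl]-5,6-(isopropylidenedioxy)cyclohex-2-en-1-one
Product: 11 pleiogenone A, (4S,5R,6R)-6-[(8Z)-heptadec-8-en-1-yl]-4,5,6-trihydroxycyclohex-2-en-1-one
Conditions: CF3CO2H/H2O (9:1), 0 °C → rt
Reagents that add atoms: none
Why: Acid hydrolysis of the ketal and the silyl ether in one operation; C6 has no α-hydrogen, C4 and C5 do not epimerise in acid, and the Z olefin and the enone are inert to these conditions.

## Compound list

1 | cis-cyclohexa-3,5-diene-1,2-diol (meso) | O[C@H]1C=CC=C[C@H]1O | starting material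
2 | (3aR,7aS)-2,2-dimethyl-3a,7a-dihydro-1,3-benzodioxole | C1=C[C@@H]2OC(C)(C)O[C@@H]2C=C1 | intermediate
3 | meso-7,8-(isopropylidenedioxy)-2,3-dioxabicyclo[2.2.2]oct-5-ene (O–O anti to dioxolane) | C1=C[C@@H]2OO[C@H]1[C@@H]1OC(C)(C)O[C@H]21 | intermediate
4 | (4S,5R,6R)-4-hydroxy-5,6-(isopropylidenedioxy)cyclohex-2-en-1-one | O=C1C=C[C@H](O)[C@H]2OC(C)(C)O[C@@H]12 | intermediate
5 | (4S,5S,6R)-4-(tert-butyldimethylsilyloxy)-5,6-(isopropylidenedioxy)cyclohex-2-en-1-one | O=C1C=C[C@H](O[Si](C)(C)C(C)(C)C)[C@H]2OC(C)(C)O[C@@H]12 | intermediate
6 | oleic acid, (9Z)-octadec-9-enoic acid | CCCCCCCC/C=C\CCCCCCCC(=O)O | starting material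
7 | 2-thioxopyridin-1(2H)-yl (9Z)-octadec-9-enoate | CCCCCCCC/C=C\CCCCCCCC(=O)On1ccccc1=S | intermediate
8 | (8Z)-1-iodoheptadec-8-ene | CCCCCCCC/C=C\CCCCCCCI | intermediate
9 | lithium dienolate of 5 (O1–Li, C1=C6, C2=C3) | [Li]OC1=C2OC(C)(C)O[C@@H]2[C@@H](O[Si](C)(C)C(C)(C)C)C=C1 | intermediate
10 | (4S,5R,6R)-4-(tert-butyldimethylsilyloxy)-6-[(8Z)-heptadec-8-en-1-yl]-5,6-(isopropylidenedioxy)cyclohex-2-en-1-one | CCCCCCCC/C=C\CCCCCCC[C@@]12OC(C)(C)O[C@@H]1[C@@H](O[Si](C)(C)C(C)(C)C)C=CC2=O | intermediate
11 | pleiogenone A, (4S,5R,6R)-6-[(8Z)-heptadec-8-en-1-yl]-4,5,6-trihydroxycyclohex-2-en-1-one | CCCCCCCC/C=C\CCCCCCC[C@]1(O)C(=O)C=C[C@H](O)[C@H]1O | target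

## Step count and risk

Total step count: 7. Longest linear sequence: 6 steps (1 → 2 → 3 → 4 → 5 → 10 → 11); the chain is made in a one-step branch (step 5).

Step 3 (key step). The most likely failure is incomplete discrimination of the two enantiotopic bridgehead protons, because the bicyclo[2.2.2] endoperoxide is more compact than the larger-ring cases and its bridgeheads sit next to the dioxolane. A second risk is onward base-induced elimination of the product during a slow reaction. The fallback sets out from 3 and uses enzymatic instead of base desymmetrisation. The O–O bond is reduced with thiourea to the meso cis-ene-1,4-diol F1. A lipase (Burkholderia cepacia lipase, vinyl acetate; or hydrolysis of the diacetate if the opposite sense is needed) then gives monoacetate F2, acetylated at the carbinol destined to be C1. Silylation of the free hydroxyl gives silyl ether acetate F3, and methanolysis (K2CO3, MeOH) gives allylic alcohol F4. Oxidation with MnO2 returns to the route at 5.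

Step 6. The most likely failure is slow C-alkylation of the hindered, tetrasubstituted α-alkoxy dienolate by an unactivated primary iodide. On warming, expulsion of the C5 oxygen followed by aromatisation, or O-alkylation, would then take over. The fallback sets out from 5 and switches to a far more nucleophilic azaenolate. Condensation with 1,1-dimethylhydrazine gives dimethylhydrazone F5. Deprotonation with LiN(iPr)2 and alkylation with 8 at −78 °C, under the same cis-fusion control, give alkylated hydrazone F6. Neutral hydrolysis (CuCl2, aqueous THF, pH 7) returns to the route at 10.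

Step 5. The most likely failure is partial Z-to-E isomerisation of the C8=C9 bond through reversible addition of iodine atoms formed by photolysis of iodoform. The fallback does not set out from 6; it builds the chain from commercial 1-decyne and 7-bromoheptan-1-ol and fixes the Z geometry by semi-hydrogenation. The lithium acetylide of 1-decyne (two equivalents, THF/DMPU) is alkylated by the bromo alcohol to give heptadec-8-yn-1-ol F7. Hydrogenation over Pd/CaCO3 poisoned with Pb(OAc)2 and quinoline gives (8Z)-heptadec-8-en-1-ol F8. An Appel reaction (I2, PPh3, imidazole) returns to the route at 8.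

## Further compounds

F1 | step 3 | meso 5,6-(isopropylidenedioxy)cyclohex-2-ene-1,4-diol (both hydroxyls anti to the dioxolane) | O[C@@H]1C=C[C@H](O)[C@H]2OC(C)(C)O[C@@H]12
F2 | step 3 | monoacetate of F1, acetate on the carbinol that becomes C1 | CC(=O)O[C@@H]1C=C[C@H](O)[C@H]2OC(C)(C)O[C@@H]12
F3 | step 3 | tert-butyldimethylsilyl ether of F2 | CC(=O)O[C@@H]1C=C[C@H](O[Si](C)(C)C(C)(C)C)[C@H]2OC(C)(C)O[C@@H]12
F4 | step 3 | allylic alcohol from deacetylation of F3 | O[C@@H]1C=C[C@H](O[Si](C)(C)C(C)(C)C)[C@H]2OC(C)(C)O[C@@H]12
F5 | step 6 | N,N-dimethylhydrazone of 5 | CN(C)N=C1C=C[C@H](O[Si](C)(C)C(C)(C)C)[C@H]2OC(C)(C)O[C@@H]12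
F6 | step 6 | N,N-dimethylhydrazone of 10 | CCCCCCCC/C=C\CCCCCCC[C@@]12OC(C)(C)O[C@@H]1[C@@H](O[Si](C)(C)C(C)(C)C)C=CC2=NN(C)C
F7 | step 5 | heptadec-8-yn-1-ol | CCCCCCCCC#CCCCCCCCO
F8 | step 5 | (8Z)-heptadec-8-en-1-ol | CCCCCCCC/C=C\CCCCCCCO
A1 | alternative 1 | (−)-quinic acid | OC(=O)[C@]1(O)C[C@@H](O)[C@@H](O)[C@H](O)C1
A2 | alternative 1 | (4R,5R)-4,5-bis(tert-butyldimethylsilyloxy)cyclohex-2-en-1-one | O=C1C=C[C@@H](O[Si](C)(C)C(C)(C)C)[C@H](O[Si](C)(C)C(C)(C)C)C1
A3 | alternative 1 | (4S,5S)-4,5-bis(tert-butyldimethylsilyloxy)cyclohex-2-en-1-one | O=C1C=C[C@H](O[Si](C)(C)C(C)(C)C)[C@@H](O[Si](C)(C)C(C)(C)C)C1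
A4 | alternative 1 | (4S,5S)-4,5-bis(tert-butyldimethylsilyloxy)-6-[(8Z)-heptadec-8-en-1-yl]cyclohex-2-en-1-one (C6 epimers) | O=C1C=C[C@H](O[Si](C)(C)C(C)(C)C)[C@@H](O[Si](C)(C)C(C)(C)C)C1CCCCCCC/C=C\CCCCCCCC
A5 | alternative 2 | 2-[(8Z)-heptadec-8-en-1-yl]phenol | CCCCCCCC/C=C\CCCCCCCc1ccccc1O
A6 | alternative 2 | (6R)-6-[(8Z)-heptadec-8-en-1-yl]-6-hydroxycyclohexa-2,4-dien-1-one | CCCCCCCC/C=C\CCCCCCC[C@@]1(O)C=CC=CC1=O
A7 | alternative 2 | 4,5-epoxide of A6, syn to the C6 hydroxyl | CCCCCCCC/C=C\CCCCCCC[C@@]1(O)[C@@H]2O[C@@H]2C=CC1=O
A8 | alternative 3 | dimethyl (4R,5R)-2,2-dimethyl-1,3-dioxolane-4,5-dicarboxylate (L-tartrate acetonide) | COC(=O)[C@@H]1OC(C)(C)O[C@H]1C(=O)OC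
A9 | alternative 3 | keto aldehyde: 4-C-[(8Z)-heptadec-8-en-1-yl]-4-hydroxy-2,3-(isopropylidenedioxy)-5-oxohexanal, configured as C4–C6 of 11 | CCCCCCCC/C=C\CCCCCCC[C@](O)(C(C)=O)[C@@H]1OC(C)(C)O[C@H]1C=O
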